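In this closed, stirred vessel J takes up L step by step, J to X, X to G, G to D, and the flask asked about is the winter run carried on to 3.0 d.

| setting | winter | autumn | flask |
|---|---|---|---|
| J | 0.050 M | 0.025 M | 0.050 M |
| L | 0.125 M | 0.125 M | 0.125 M |
| temperature | 110 °C | 95 °C | 110 °C |
| remark | the very flask that is asked about, followed so far | run made earlier |  |
| time |  |  | 3.0 d |

| run | time / h | D / % | J / % |
|---|---|---|---|
| winter | 2.50 | 3.3 | 35.1 |
| winter | 6.00 | 7.7 | 12.5 |
| winter | 12.0 | 9.6 | 3.3 |
| winter | 20.0 | 10.3 | 0.7 |
| winter | 25.0 | 8.9 | 1.1 |
| winter | 30.0 | 9.3 | 0.4 |
| winter | 40.0 | 8.6 | 0.9 |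
| autumn | 0.667 | 0.4 | 87.2 |
| autumn | 2.00 | 0 | 67.5 |
| autumn | 3.00 | 1.5 | 55.6 |
| autumn | 5.00 | 2.7 | 39.0 |
| autumn | 8.00 | 5.2 | 23.2 |
| autumn | 10.0 | 7.2 | 16.7 |
| autumn | 12.0 | 8.0 | 12.0 |

(standard deviation of a reading: 0.5 percentage points)

- north-east: at 3.0 d take out 90% of the D then present, then wait 3.0 d
- south-west: change nothing and wait 3.0 d more
- south-east: at 3.0 d raise the temperature by 15 K, then wait 3.0 d
- east: at 3.0 d add L, 50.0% of the amount charged, then wait 3.0 d

- D, in percent of the J first charged, at 3.0 d
- what to do for the largest gain in D; "none" if nothing gains more than 2 percentage points (north-east / south-west / south-east / east / none)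
- D present, with what was taken out counted in, in percent of the J first charged, after south-west
- D present, with what was taken out counted in, in percent of the J first charged, after east

- removed D is counted in
- the numbers in the tables scatter with a standard deviation of 0.5 percentage points
- on the list of suspects stand: L + X -> G; L + G <-> D; J + L -> X
- additions bring no volume worth counting

Is D in the winter run still climbing? The readings say no, for D stood at 10.3% at 20.0 h and at 8.6% at 40.0 h, a fall of 1.7 percentage points against a scatter of 0.5 points, and among the suspects L + G <-> D runs both ways, so I freeze a ratio and not a rate.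

Which ratio? Each J that reached G has cost 2 L and each that reached D 3, and the J charge is 0.400 of the L charge, so with J and X counted as gone the last reading leaves a fraction 0.166 of the L charge free, which gives 0.568 for the hold number q, D over G divided by the fraction of the L charge still free, a reading that carries the scatter of D and belongs to 110 °C.

But X was never read, so what if some remains? Then free L is larger and G smaller than I counted, and these two errors pull q in opposite directions, so I keep it.

What does q commit you to? With the pool of G and D and with q unchanged, I reckon that D at 3.0 d stays near 8.60% and that waiting adds nothing. After east, D over the rest of the pool equals q times a free fraction that shrinks as D takes its share, a quadratic that gives 25.4%. North-east adds no L and shrinks the pool, so by q the D that grows back stays under what stood before, and I reckon the gain below the 7.7 points taken out, which is less than east's 17 points. I cannot reckon south-east from q, but I choose east.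

The forecast, noting that “G rises while L falls”, gives 9% at 3.0 d, 8.6% after south-west and 24% after east, and it also chooses east.

The flask gives 8.71% at 3.0 d, then 8.54% after south-west and 25.2% after east, and east gains 16 points.

    L + X → G (k = 1.90 M⁻¹ h⁻¹, Ea = 102 kJ mol⁻¹)
    L + G ⇌ D (K = 4.50 M⁻¹, k = 11.0 M⁻¹ h⁻¹, Ea = 73.0 kJ mol⁻¹, ΔH = −2.00 kJ mol⁻¹)
    J + L → X (k = 4.20 M⁻¹ h⁻¹, Ea = 74.0 kJ mol⁻¹)
    (constants at 110 °C)

D in the flask is under thermodynamic control, and the back reaction of D to L + G is the main reason it stays low: the run without that step reaches 72.5% against 8.71%, while the falling level of L is a part of the reason. With 17.4% of the L left at 72.0 h, q gives a D over G of 0.0988, and the flask holds 0.0977. With J and the time held, an L charge of 0.106 M or 0.142 M moves the answer by 5 points.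

For the neighbour with 0.030 M of J, the same quadratic with q gives 21.1% of D. The computed neighbour holds 20.9%, with 47% of its L still free.

The numbers in the tables were computed for an exercise.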